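The slow end of the gamma run was where I started: between 50.0 min and 90.0 min L rose by 2 percentage points, and by my subtraction 14.5% of the charged Q remained at the last reading.

| flask | D | Q | remark | time |
|---|---|---|---|---|
| gamma | 0.11 M | 0.070 M | run made earlier |  |
| alder | 0.050 M | 0.200 M |  | 2.5 h |
| ash | 0.10 M | 0.0700 M |  | 2.5 h |

- gamma (time / min: L / %): 8.00: 33.7; 15.0: 43.9; 25.0: 47.1; 50.0: 52.4; 90.0: 54.4

(readings scatter by 0.5 percentage points)

* the winner by amount of L, in percent of the D charged; "neither" if no more than 2 percentage points parts them (alder / ash / neither)
* how much L is there at the end, in percent of the D charged: alder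
* how much L is there at the end, in percent of the D charged: ash

1. From above: each L takes one D and one Q. Alder charged more Q than D, so its bound was 100%. Ash charged less Q than D, so its bound was 70.0%.

2. From below: by the proposed steps, G-making over L-making goes as cJ/cQ, and J comes from D. So I defined a waste factor w (a selectivity factor): D not found as L, per L, divided by the charged cD/cQ. Gamma's last reading gave 0.533, a value that carries the scatter of that reading.

3. That w counted any J still present as waste, and it included gamma's thin late Q. Alder and ash both had more Q per D than gamma, so I took w as their upper limit. On that assumption, which is an estimate and not a proof, the L share was at least the inverse of one plus w·cD/cQ: 88.2% for alder and 56.8% for ash.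

4. Alder's estimated lower limit stood 18 points above ash's upper bound, well beyond the margin of 2 points, so I committed to alder.

5. The forecast gave alder, with 95% for alder and 59% for ash, both inside my brackets, and said of alder “Q is in large excess”.

The flasks gave alder as winner, with 93.9% in alder and 59.7% in ash, inside both brackets.

    D → J (k = 0.590 min⁻¹)
    Q + J → L (k = 1.90 L mol⁻¹ min⁻¹)
    2 J → G (k = 0.740 L mol⁻¹ min⁻¹)

In alder, the L step had 98% of its turnover behind it after 0.250 h, and the flask ended with G at 6.07% and 77% of its Q. In ash, J stood at 1.99% beside 16.9% of its Q at 1.25 h, while L moved from 58.2% to 59.7% by 2.50 h. Reckoned from these results, w was 0.258 in alder and 0.473 in ash, both below gamma's 0.533. For a neighbour of alder with 0.080 M of Q, the same reckoning with gamma's w gives an estimated lower limit of 75.0%; that neighbour gave 81.4%.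

The data were computed for an exercise.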